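The ester‑bearing cyclopentane (ring E: C8, C13, C14, C15, C9) is cut at C8–C13 and C14–C15. Ring E is a methylenecyclopentane whose exocyclic alkene is the tetrasubstituted C9=C10 bond, so C8–C9(=C10)–C15 is a trimethylenemethane and C13–C14(CO2Me) is methyl acrylate. In one operation zerovalent palladium ionises a C15 carbonate, the bridgehead lactam C8–H is deprotonated, and the zwitterion adds across methyl acrylate: both ring bonds, the quaternary C8 next to quaternary C5, the C15 stereocentre and the C9=C10 alkene arise together. The precursor is a tetracyclic lactam without C13, C14 and C22, in which the nine‑membered azacycle, the δ‑lactam and the cyclopentene‑fused cycloheptene are already closed.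

Key step: step 27

Remark: atoms carry the Daphniphyllum numbering: C22 ester carbon, C14 (CH–CO2Me), C13 (CH2), C8 (quaternary, α to lactam C1), C9=C10, C15 (allylic CH), C16, C17, C11, C12, C6, C7 (NCH2), C5 (quaternary; C21 = CH2OAc), C4, C3, C2 (CHOH), C18 (CHMe, methyl C20), C19 (NCH2); rings: L = δ‑lactam, M = nine‑membered azacycle, S = cycloheptene, F = cyclopentene, E = ester‑bearing cyclopentane.

**Fragment 1: the C19–C18–C2–C3 aldehyde (steps 1–4)**

Step 1
Reactants: 1 (S)-4-benzyl-3-propionyl-1,3-oxazolidin-2-one; 2 acrolein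
Product: 3 (S)-4-benzyl-3-[(2S,3R)-3-hydroxy-2-methylpent-4-enoyl]-1,3-oxazolidin-2-one
Conditions: Bu2BOTf, iPr2NEt, CH2Cl2, −78 to 0 °C; then pH 7 buffer, MeOH, H2O2
Reagents that add atoms: none
Why: Evans syn‑aldol reaction: the (Z)‑boron enolate reacts through a chair transition state on the face left open by the (S)‑benzyl auxiliary, which should set C18 and C2 as the syn (2S,3R) pair needed for the C18 methyl and the C2 hydroxyl.

Step 2
Reactants: 3 (S)-4-benzyl-3-[(2S,3R)-3-hydroxy-2-methylpent-4-enoyl]-1,3-oxazolidin-2-one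
Product: 4 (S)-4-benzyl-3-[(2S,3R)-3-(tert-butyldimethylsilyloxy)-2-methylpent-4-enoyl]-1,3-oxazolidin-2-one
Conditions: TBSOTf, 2,6-lutidine, CH2Cl2, −78 to 0 °C
Reagents that add atoms: tert-butyldimethylsilyl trifluoromethanesulfonate, CC(C)(C)[Si](C)(C)OS(=O)(=O)C(F)(F)F
Why: Silyl ether formation with the silyl triflate protects the hindered C2 hydroxyl for the whole route and touches no stereocentre.

Step 3
Reactants: 4 (S)-4-benzyl-3-[(2S,3R)-3-(tert-butyldimethylsilyloxy)-2-methylpent-4-enoyl]-1,3-oxazolidin-2-one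
Product: 5 (2R,3R)-3-(tert-butyldimethylsilyloxy)-2-methylpent-4-en-1-ol
Conditions: LiBH4, MeOH (1 equiv), Et2O, 0 °C
Reagents that add atoms: none
Why: Reductive cleavage of the N‑acyl oxazolidinone by LiBH4 should release the primary alcohol (later C19) and the auxiliary without epimerising C18.

Step 4
Reactants: 5 (2R,3R)-3-(tert-butyldimethylsilyloxy)-2-methylpent-4-en-1-ol
Product: 6 (2S,3R)-3-(tert-butyldimethylsilyloxy)-2-methylpent-4-enal
Conditions: Dess–Martin periodinane, CH2Cl2, 0 °C to rt
Reagents that add atoms: none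
Why: Dess–Martin oxidation gives the α‑branched aldehyde under non‑basic conditions that should leave C18 intact.

**Fragment 2: the ring F building block (steps 5–8)**

Step 5
Reactants: 7 cyclopentane-1,3-dione
Product: 8 2-bromo-3-hydroxycyclopent-2-en-1-one
Conditions: NBS, CH2Cl2, 0 °C
Reagents that add atoms: N-bromosuccinimide, O=C1CCC(=O)N1Br
Why: Electrophilic bromination of the enolised 1,3‑dione at its nucleophilic central carbon places bromine on the later C9.

Step 6
Reactants: 8 2-bromo-3-hydroxycyclopent-2-en-1-one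
Product: 9 2-bromo-3-iodocyclopent-2-en-1-one
Conditions: PPh3, I2, Et3N, MeCN, rt
Reagents that add atoms: iodine, II
Why: The vinylogous acid is converted into the β‑iodo enone by Ph3P·I2 (oxyphosphonium formation, then addition–elimination by iodide), which puts two halides of different reactivity on the later C9 and C10.

Step 7
Reactants: 9 2-bromo-3-iodocyclopent-2-en-1-one
Product: 10 (S)-2-bromo-3-iodocyclopent-2-en-1-ol
Conditions: (R)-2-methyl-CBS-oxazaborolidine (10 mol%), BH3·SMe2, THF, −20 °C; then MeOH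
Reagents that add atoms: none
Why: CBS reduction: the bromoalkene arm acts as the large group, so the (R)‑oxazaborolidine should give the (S)‑carbinol, which sets C15 under reagent control.

Step 8
Reactants: 10 (S)-2-bromo-3-iodocyclopent-2-en-1-ol
Product: 11 (S)-[(2-bromo-3-iodocyclopent-2-en-1-yl)oxy]triethylsilane
Conditions: TESCl, imidazole, CH2Cl2, 0 °C
Reagents that add atoms: chlorotriethylsilane, CC[Si](Cl)(CC)CC
Why: Silylation masks the allylic alcohol during the two later palladium steps as an ether that can be removed in the presence of TBS ethers.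

**Main line: C6, C5 and ring L (steps 9–19)**

Step 9
Reactants: 12 [(but-3-en-1-yloxy)methyl]benzene; 13 (E)-but-2-enal
Product: 14 (E)-5-(benzyloxy)pent-2-enal
Conditions: second-generation Hoveyda–Grubbs catalyst (2 mol%), 13 (5 equiv), CH2Cl2, 40 °C
Reagents that add atoms: none
Why: Olefin cross‑metathesis of the terminal alkene with crotonaldehyde should give the E‑enal with loss of propene.

Step 10
Reactants: 14 (E)-5-(benzyloxy)pent-2-enal; 15 nitromethane
Product: 16 (S)-5-(benzyloxy)-3-(nitromethyl)pentanal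
Conditions: (R)-2-[diphenyl(trimethylsilyloxy)methyl]pyrrolidine (10 mol%), PhCO2H (10 mol%), MeOH, rt
Reagents that add atoms: none
Why: Iminium‑catalysed Michael addition: the (R)‑diarylprolinol silyl ether shields one face of the E‑iminium ion, so the nitromethyl group (later C7 and N) should enter to give the (S)‑configured C6.

Step 11
Reactants: 16 (S)-5-(benzyloxy)-3-(nitromethyl)pentanal
Product: 17 (S)-5-(benzyloxy)-3-(nitromethyl)pentanoic acid
Conditions: NaClO2, NaH2PO4, 2-methylbut-2-ene, t-BuOH/H2O, 0 °C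
Reagents that add atoms: sodium chlorite, [Na+].[O-]Cl=O
Why: Pinnick oxidation converts the aldehyde (C21) into the acid without touching the nitro group or C6.

Step 12
Reactants: 17 (S)-5-(benzyloxy)-3-(nitromethyl)pentanoic acid
Product: 19 (S)-4-[2-(benzyloxy)ethyl]pyrrolidin-2-one, via amino acid 18 (not isolated)
Conditions: NiCl2·6H2O, NaBH4, MeOH, 0 °C; then toluene, 110 °C
Reagents that add atoms: none
Why: Nickel boride reduction of the nitro group gives the γ‑amino acid, which closes to the five‑membered lactam on heating (lactamisation) with C6 untouched.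

Step 13
Reactants: 19 (S)-4-[2-(benzyloxy)ethyl]pyrrolidin-2-one
Product: 20 tert-butyl (S)-4-[2-(benzyloxy)ethyl]-2-oxopyrrolidine-1-carboxylate
Conditions: Boc2O, DMAP (cat.), Et3N, CH2Cl2, rt
Reagents that add atoms: di-tert-butyl dicarbonate, CC(C)(C)OC(=O)OC(=O)OC(C)(C)C
Why: N‑Acylation makes the lactam α‑protons more acidic and turns the ring carbonyl into an imide‑type carbonyl for the later reductive opening.

Step 14
Reactants: 20 tert-butyl (S)-4-[2-(benzyloxy)ethyl]-2-oxopyrrolidine-1-carboxylate; 21 acetaldehyde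
Product: 24 tert-butyl (S,E)-4-[2-(benzyloxy)ethyl]-3-ethylidene-2-oxopyrrolidine-1-carboxylate, via aldol adduct 22 (not isolated), via mesylate 23 (not isolated)
Conditions: LiHMDS, THF, −78 °C; MeCHO; MsCl, −78 to 0 °C; DBU, rt
Reagents that add atoms: none
Why: Aldol addition of the lithium enolate, mesylation and E1cB elimination (aldol condensation) give the α‑ethylidene lactam, and the stereocentre formed transiently at C5 is erased.

Step 15
Reactants: 24 tert-butyl (S,E)-4-[2-(benzyloxy)ethyl]-3-ethylidene-2-oxopyrrolidine-1-carboxylate; 25 ethyl bromoacetate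
Product: 26 tert-butyl (3R,4S)-4-[2-(benzyloxy)ethyl]-3-(2-ethoxy-2-oxoethyl)-2-oxo-3-vinylpyrrolidine-1-carboxylate
Conditions: LDA, HMPA, THF, −78 °C; 25, −78 to −40 °C
Reagents that add atoms: none
Why: Deconjugative alkylation: γ‑deprotonation gives the extended enolate, which is alkylated at the α‑carbon (C5) on the face anti to the C6 side chain, so the quaternary C5 should form with the acetate arm (C8, C1) trans and the vinyl group (C4) cis to that chain.

Step 16
Reactants: 26 tert-butyl (3R,4S)-4-[2-(benzyloxy)ethyl]-3-(2-ethoxy-2-oxoethyl)-2-oxo-3-vinylpyrrolidine-1-carboxylate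
Product: 28 tert-butyl {(S)-4-(benzyloxy)-2-[(R)-5-oxo-3-vinyloxolan-3-yl]butyl}carbamate, via hydroxy ester 27 (not isolated)
Conditions: NaBH4, EtOH, 0 °C to rt; then PPTS (cat.), toluene, 80 °C
Reagents that add atoms: none
Why: Reductive ring‑opening of the N‑Boc lactam: NaBH4 reduces the imide‑type ring carbonyl (C21) in preference to the ethyl ester, and the neopentyl alcohol lactonises onto the ester arm (Thorpe–Ingold effect), which fixes C21 at the alcohol level and masks it.

Step 17
Reactants: 28 tert-butyl {(S)-4-(benzyloxy)-2-[(R)-5-oxo-3-vinyloxolan-3-yl]butyl}carbamate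
Product: 29 (S)-4-(benzyloxy)-2-[(R)-5-oxo-3-vinyloxolan-3-yl]butan-1-aminium trifluoroacetate
Conditions: TFA, CH2Cl2, 0 °C
Reagents that add atoms: trifluoroacetic acid, OC(=O)C(F)(F)F
Why: Acidolysis of the Boc carbamate gives the ammonium salt, in which nitrogen cannot attack the lactone before the next step.

Step 18
Reactants: 29 (S)-4-(benzyloxy)-2-[(R)-5-oxo-3-vinyloxolan-3-yl]butan-1-aminium trifluoroacetate; 6 (2S,3R)-3-(tert-butyldimethylsilyloxy)-2-methylpent-4-enal
Product: 31 (4R,5S)-5-[2-(benzyloxy)ethyl]-1-[(2R,3R)-3-(tert-butyldimethylsilyloxy)-2-methylpent-4-en-1-yl]-4-(hydroxymethyl)-4-vinylpiperidin-2-one, via secondary amine 30 (not isolated)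
Conditions: Et3N (1 equiv), NaBH(OAc)3, ClCH2CH2Cl, rt; then 2-hydroxypyridine (cat.), toluene, 100 °C
Reagents that add atoms: none
Why: Reductive amination of the α‑branched aldehyde (fast iminium reduction under weakly acidic conditions should preserve C18) followed by intramolecular aminolysis of the γ‑lactone (O‑to‑N acyl transfer) closes ring L and frees the C21 hydroxyl.

Step 19
Reactants: 31 (4R,5S)-5-[2-(benzyloxy)ethyl]-1-[(2R,3R)-3-(tert-butyldimethylsilyloxy)-2-methylpent-4-en-1-yl]-4-(hydroxymethyl)-4-vinylpiperidin-2-one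
Product: 32 (4R,5S)-5-[2-(benzyloxy)ethyl]-4-[(tert-butyldimethylsilyloxy)methyl]-1-[(2R,3R)-3-(tert-butyldimethylsilyloxy)-2-methylpent-4-en-1-yl]-4-vinylpiperidin-2-one
Conditions: TBSCl, imidazole, DMF, 40 °C
Reagents that add atoms: tert-butyldimethylsilyl chloride, CC(C)(C)[Si](C)(C)Cl
Why: Silyl ether formation protects the neopentyl C21 hydroxyl against the bases and organometallics that follow.

**Main line: rings M, F and S (steps 20–26)**

Step 20
Reactants: 32 (4R,5S)-5-[2-(benzyloxy)ethyl]-4-[(tert-butyldimethylsilyloxy)methyl]-1-[(2R,3R)-3-(tert-butyldimethylsilyloxy)-2-methylpent-4-en-1-yl]-4-vinylpiperidin-2-one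
Product: 33 ring L/M bicyclic lactam with Z-C3=C4 alkene (2,21-bis-O-TBS 11-O-benzyl)
Conditions: second-generation Grubbs catalyst (10 mol%), toluene (1 mM), 80 °C
Reagents that add atoms: none
Why: Ring‑closing metathesis of the two monosubstituted alkenes, held 1,4 across the δ‑lactam, should close the nine‑membered ring M with loss of ethene, the ring size enforcing the Z alkene.

Step 21
Reactants: 33 ring L/M bicyclic lactam with Z-C3=C4 alkene (2,21-bis-O-TBS 11-O-benzyl)
Product: 34 ring L/M bicyclic lactam C11 alcohol (2,21-bis-O-TBS)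
Conditions: H2 (1 atm), Pd/C, EtOAc, rt
Reagents that add atoms: none
Why: Catalytic hydrogenation saturates the only alkene (C3=C4) and hydrogenolyses the benzyl ether in the same operation.

Step 22
Reactants: 34 ring L/M bicyclic lactam C11 alcohol (2,21-bis-O-TBS)
Product: 35 ring L/M bicyclic lactam C11 iodide (2,21-bis-O-TBS)
Conditions: I2, PPh3, imidazole, CH2Cl2, 0 °C to rt
Reagents that add atoms: iodine, II
Why: Appel‑type iodination converts the only free (primary) alcohol into the iodide needed for zinc insertion.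

Step 23
Reactants: 35 ring L/M bicyclic lactam C11 iodide (2,21-bis-O-TBS); 11 (S)-[(2-bromo-3-iodocyclopent-2-en-1-yl)oxy]triethylsilane
Product: 37 ring L/M bicyclic lactam carrying the (S)-2-bromo-3-(triethylsilyloxy)cyclopent-1-enyl unit at C11 (2,21-bis-O-TBS), via alkylzinc iodide 36 (not isolated)
Conditions: Zn, LiCl, THF, 40 °C; then 11, Pd2(dba)3 (2.5 mol%), SPhos (10 mol%), THF, rt
Reagents that add atoms: none
Why: Negishi coupling: the alkylzinc iodide couples at the carbon–iodine bond of 11, which adds to zerovalent palladium much faster than the neighbouring carbon–bromine bond, and so forms C10–C11 and keeps the bromide on C9.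

Step 24
Reactants: 37 ring L/M bicyclic lactam carrying the (S)-2-bromo-3-(triethylsilyloxy)cyclopent-1-enyl unit at C11 (2,21-bis-O-TBS)
Product: 38 tetracyclic lactam (rings L/M/S/F) with C8-H and 15-O-TES (2,21-bis-O-TBS)
Conditions: Pd2(dba)3 (5 mol%), Xantphos (12 mol%), KHMDS, toluene, 70 °C
Reagents that add atoms: none
Why: Palladium‑catalysed intramolecular α‑alkenylation of the lactam enolate with the vinyl bromide closes the seven‑membered ring S (C8–C9), and C8 can only bond so that its hydrogen is exo to the new bicyclo[4.3.1] lactam, so its configuration follows from C5 and C6.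

Step 25
Reactants: 38 tetracyclic lactam (rings L/M/S/F) with C8-H and 15-O-TES (2,21-bis-O-TBS)
Product: 39 tetracyclic C15 allylic alcohol (2,21-bis-O-TBS)
Conditions: HF·pyridine, pyridine, THF, 0 °C
Reagents that add atoms: none
Why: Buffered fluoride cleaves the triethylsilyl ether much faster than the two TBS ethers (selective desilylation) and avoids acid that could ionise the allylic position.

Step 26
Reactants: 39 tetracyclic C15 allylic alcohol (2,21-bis-O-TBS)
Product: 40 tetracyclic C15 tert-butyl carbonate (2,21-bis-O-TBS)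
Conditions: Boc2O, DMAP, CH2Cl2, 0 °C to rt
Reagents that add atoms: di-tert-butyl dicarbonate, CC(C)(C)OC(=O)OC(=O)OC(C)(C)C
Why: Carbonate formation gives a leaving group that on ionisation releases tert‑butoxide, the internal base of the next step.

**Key step and endgame (steps 27–30)**

Step 27
Reactants: 40 tetracyclic C15 tert-butyl carbonate (2,21-bis-O-TBS); 41 methyl acrylate
Product: 42 pentacyclic methyl ester with the C14 ester exo (14-epimer; 2,21-bis-O-TBS)
Conditions: Pd2(dba)3·CHCl3 (5 mol%), P(OiPr)3 (30 mol%), 41 (10 equiv), THF, 50 °C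
Reagents that add atoms: none
Why: Proposed new method: zerovalent palladium ionises the allylic tert‑butyl carbonate with inversion to a π‑allyl complex over C15–C9–C10 and releases CO2 and tert‑butoxide, which removes the C8–H that is acidified by the lactam carbonyl and the adjacent cationic π‑allyl unit; the lactam‑stabilised trimethylenemethane–palladium zwitterion adds through C8 to the β‑carbon (C13) of methyl acrylate, and the ester enolate then attacks the C15 terminus and regenerates the catalyst. The closest known reaction type is the palladium‑catalysed [3+2] cycloaddition of acceptor‑substituted trimethylenemethane donors made from 2‑(cyanomethyl)‑, 2‑(sulfonylmethyl)‑ or 2‑(2,2,2‑trifluoroethyl)allyl carbonates by ionisation and in situ deprotonation; a lactam as acidifying group and a ring‑embedded bridgehead donor carbon have not been shown, although the bicyclo[4.3.1] lactam (bridge sum eight) can accommodate a bridgehead enolate. Ring E closes in two events, an intermolecular Michael addition (C8–C13) and an intramolecular allylic alkylation (C14–C15) of the kind that ends every palladium–trimethylenemethane cycloaddition. C8 can only be attacked on its exo lobe because rings L and S hold its other three bonds, so its configuration follows from C5 and C6; C15 results from double inversion, C14 taking the place of the carbonate oxygen set in step 7. The step needs closure at C15 and not at C10, which the full substitution of C10 and the gain of the tetrasubstituted C9=C10 alkene should secure, and it needs Michael addition to outrun β‑hydride loss from the π‑allyl complex, which the large excess of acrylate serves. C14 is expected with the ester exo (trans to C16, the less hindered arrangement and the one favoured under the tert‑butoxide present) and is corrected in step 28.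

Step 28
Reactants: 42 pentacyclic methyl ester with the C14 ester exo (14-epimer; 2,21-bis-O-TBS)
Product: 43 pentacyclic methyl ester with the target C14 configuration (2,21-bis-O-TBS)
Conditions: LDA, THF, −78 °C; then 2,6-di-tert-butyl-4-methylphenol, −78 °C
Reagents that add atoms: none
Why: Enolisation of the only acidic site (C14; C8 is quaternary) and kinetic protonation by the hindered phenol on the open convex face of the cup‑shaped bicyclo[3.3.0]octene (the face of H15, away from C16 and the C5 bridge) should place H14 cis to H15 and the ester cis to C16 as in the target, and both C14 epimers converge.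

Step 29
Reactants: 43 pentacyclic methyl ester with the target C14 configuration (2,21-bis-O-TBS)
Product: 44 C2,C21-diol (21-deacetyl target)
Conditions: HF·pyridine (excess), pyridine, THF, 0 °C to rt
Reagents that add atoms: none
Why: Fluoride‑mediated desilylation removes both TBS ethers under non‑basic conditions that should not epimerise C14.

Step 30
Reactants: 44 C2,C21-diol (21-deacetyl target)
Product: 45 CNP0296366.1 (target)
Conditions: AcCl (1.1 equiv), 2,4,6-collidine, CH2Cl2, −78 °C
Reagents that add atoms: acetyl chloride, CC(=O)Cl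
Why: Selective O‑acylation: the primary C21 hydroxyl should be acetylated much faster than the secondary C2 hydroxyl, which is flanked by the methyl‑bearing C18 inside the nine‑membered ring.

**Compound list**

1 | (S)-4-benzyl-3-propionyl-1,3-oxazolidin-2-one | CCC(=O)N1[C@@H](Cc2ccccc2)COC1=O | starting material
2 | acrolein | C=CC=O | starting material
3 | (S)-4-benzyl-3-[(2S,3R)-3-hydroxy-2-methylpent-4-enoyl]-1,3-oxazolidin-2-one | C=C[C@@H](O)[C@H](C)C(=O)N1[C@@H](Cc2ccccc2)COC1=O | intermediate
4 | (S)-4-benzyl-3-[(2S,3R)-3-(tert-butyldimethylsilyloxy)-2-methylpent-4-enoyl]-1,3-oxazolidin-2-one | C=C[C@@H](O[Si](C)(C)C(C)(C)C)[C@H](C)C(=O)N1[C@@H](Cc2ccccc2)COC1=O | intermediate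
5 | (2R,3R)-3-(tert-butyldimethylsilyloxy)-2-methylpent-4-en-1-ol | C=C[C@@H](O[Si](C)(C)C(C)(C)C)[C@H](C)CO | intermediate
6 | (2S,3R)-3-(tert-butyldimethylsilyloxy)-2-methylpent-4-enal | C=C[C@@H](O[Si](C)(C)C(C)(C)C)[C@H](C)C=O | intermediate
7 | cyclopentane-1,3-dione | O=C1CCC(=O)C1 | starting material
8 | 2-bromo-3-hydroxycyclopent-2-en-1-one | O=C1CCC(O)=C1Br | intermediate
9 | 2-bromo-3-iodocyclopent-2-en-1-one | O=C1CCC(I)=C1Br | intermediate
10 | (S)-2-bromo-3-iodocyclopent-2-en-1-ol | O[C@H]1CCC(I)=C1Br | intermediate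
11 | (S)-[(2-bromo-3-iodocyclopent-2-en-1-yl)oxy]triethylsilane | CC[Si](CC)(CC)O[C@H]1CCC(I)=C1Br | intermediate
12 | [(but-3-en-1-yloxy)methyl]benzene | C=CCCOCc1ccccc1 | starting material
13 | (E)-but-2-enal | C/C=C/C=O | starting material
14 | (E)-5-(benzyloxy)pent-2-enal | O=C/C=C/CCOCc1ccccc1 | intermediate
15 | nitromethane | C[N+](=O)[O-] | starting material
16 | (S)-5-(benzyloxy)-3-(nitromethyl)pentanal | O=CC[C@@H](C[N+](=O)[O-])CCOCc1ccccc1 | intermediate
17 | (S)-5-(benzyloxy)-3-(nitromethyl)pentanoic acid | O=C(O)C[C@@H](C[N+](=O)[O-])CCOCc1ccccc1 | intermediate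
18 | (S)-3-(aminomethyl)-5-(benzyloxy)pentanoic acid | NC[C@@H](CCOCc1ccccc1)CC(=O)O | intermediate
19 | (S)-4-[2-(benzyloxy)ethyl]pyrrolidin-2-one | O=C1C[C@H](CCOCc2ccccc2)CN1 | intermediate
20 | tert-butyl (S)-4-[2-(benzyloxy)ethyl]-2-oxopyrrolidine-1-carboxylate | O=C1C[C@H](CCOCc2ccccc2)CN1C(=O)OC(C)(C)C | intermediate
21 | acetaldehyde | CC=O | starting material
22 | tert-butyl (3R,4S)-4-[2-(benzyloxy)ethyl]-3-(1-hydroxyethyl)-2-oxopyrrolidine-1-carboxylate (lithium alkoxide in the flask; carbinol carbon unassigned) | CC(O)[C@H]1[C@H](CCOCc2ccccc2)CN(C(=O)OC(C)(C)C)C1=O | intermediate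
23 | tert-butyl (3R,4S)-4-[2-(benzyloxy)ethyl]-3-[1-(methylsulfonyloxy)ethyl]-2-oxopyrrolidine-1-carboxylate | CC(OS(C)(=O)=O)[C@H]1[C@H](CCOCc2ccccc2)CN(C(=O)OC(C)(C)C)C1=O | intermediate
24 | tert-butyl (S,E)-4-[2-(benzyloxy)ethyl]-3-ethylidene-2-oxopyrrolidine-1-carboxylate | C/C=C1\[C@H](CCOCc2ccccc2)CN(C(=O)OC(C)(C)C)C1=O | intermediate
25 | ethyl bromoacetate | CCOC(=O)CBr | starting material
26 | tert-butyl (3R,4S)-4-[2-(benzyloxy)ethyl]-3-(2-ethoxy-2-oxoethyl)-2-oxo-3-vinylpyrrolidine-1-carboxylate | C=C[C@]1(CC(=O)OCC)[C@H](CCOCc2ccccc2)CN(C(=O)OC(C)(C)C)C1=O | intermediate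
27 | ethyl (R)-3-{(S)-4-(benzyloxy)-1-[(tert-butoxycarbonyl)amino]butan-2-yl}-3-(hydroxymethyl)pent-4-enoate | C=C[C@](CO)(CC(=O)OCC)[C@H](CCOCc1ccccc1)CNC(=O)OC(C)(C)C | intermediate
28 | tert-butyl {(S)-4-(benzyloxy)-2-[(R)-5-oxo-3-vinyloxolan-3-yl]butyl}carbamate | C=C[C@@]1(COC(=O)C1)[C@H](CCOCc2ccccc2)CNC(=O)OC(C)(C)C | intermediate
29 | (S)-4-(benzyloxy)-2-[(R)-5-oxo-3-vinyloxolan-3-yl]butan-1-aminium trifluoroacetate | C=C[C@@]1(COC(=O)C1)[C@H](CCOCc2ccccc2)C[NH3+].[O-]C(=O)C(F)(F)F | intermediate
30 | (R)-4-{(S)-4-(benzyloxy)-1-[((2R,3R)-3-(tert-butyldimethylsilyloxy)-2-methylpent-4-en-1-yl)amino]butan-2-yl}-4-vinyloxolan-2-one | C=C[C@@]1(COC(=O)C1)[C@H](CCOCc2ccccc2)CNC[C@@H](C)[C@H](O[Si](C)(C)C(C)(C)C)C=C | intermediate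
31 | (4R,5S)-5-[2-(benzyloxy)ethyl]-1-[(2R,3R)-3-(tert-butyldimethylsilyloxy)-2-methylpent-4-en-1-yl]-4-(hydroxymethyl)-4-vinylpiperidin-2-one | O=C1C[C@](C=C)(CO)[C@H](CCOCc2ccccc2)CN1C[C@@H](C)[C@H](O[Si](C)(C)C(C)(C)C)C=C | intermediate
32 | (4R,5S)-5-[2-(benzyloxy)ethyl]-4-[(tert-butyldimethylsilyloxy)methyl]-1-[(2R,3R)-3-(tert-butyldimethylsilyloxy)-2-methylpent-4-en-1-yl]-4-vinylpiperidin-2-one | O=C1C[C@](C=C)(CO[Si](C)(C)C(C)(C)C)[C@H](CCOCc2ccccc2)CN1C[C@@H](C)[C@H](O[Si](C)(C)C(C)(C)C)C=C | intermediate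
33 | ring L/M bicyclic lactam with Z-C3=C4 alkene (2,21-bis-O-TBS, 11-O-benzyl; C2, C5, C6, C18 as in the target) | O=C1C[C@]2(CO[Si](C)(C)C(C)(C)C)[C@H](CCOCc3ccccc3)CN1C[C@@H](C)[C@H](O[Si](C)(C)C(C)(C)C)/C=C\2 | intermediate
34 | ring L/M bicyclic lactam C11 alcohol (2,21-bis-O-TBS) | O=C1C[C@]2(CO[Si](C)(C)C(C)(C)C)[C@H](CCO)CN1C[C@@H](C)[C@H](O[Si](C)(C)C(C)(C)C)CC2 | intermediate
35 | ring L/M bicyclic lactam C11 iodide (2,21-bis-O-TBS) | O=C1C[C@]2(CO[Si](C)(C)C(C)(C)C)[C@H](CCI)CN1C[C@@H](C)[C@H](O[Si](C)(C)C(C)(C)C)CC2 | intermediate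
36 | C11 alkylzinc iodide of 35 | O=C1C[C@]2(CO[Si](C)(C)C(C)(C)C)[C@H](CC[Zn]I)CN1C[C@@H](C)[C@H](O[Si](C)(C)C(C)(C)C)CC2 | intermediate
37 | ring L/M bicyclic lactam carrying the (S)-2-bromo-3-(triethylsilyloxy)cyclopent-1-enyl unit at C11 (2,21-bis-O-TBS) | O=C1C[C@]2(CO[Si](C)(C)C(C)(C)C)[C@H](CCC3=C(Br)[C@@H](O[Si](CC)(CC)CC)CC3)CN1C[C@@H](C)[C@H](O[Si](C)(C)C(C)(C)C)CC2 | intermediate
38 | tetracyclic lactam (rings L/M/S/F) with C8-H and 15-O-TES (2,21-bis-O-TBS; C15 S) | [C@@H]23C(=O)N4C[C@@H](CCC5=C2[C@@H](O[Si](CC)(CC)CC)CC5)[C@]3(CO[Si](C)(C)C(C)(C)C)CC[C@@H](O[Si](C)(C)C(C)(C)C)[C@H](C)C4 | intermediate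
39 | tetracyclic C15 allylic alcohol (2,21-bis-O-TBS) | [C@@H]23C(=O)N4C[C@@H](CCC5=C2[C@@H](O)CC5)[C@]3(CO[Si](C)(C)C(C)(C)C)CC[C@@H](O[Si](C)(C)C(C)(C)C)[C@H](C)C4 | intermediate
40 | tetracyclic C15 tert-butyl carbonate (2,21-bis-O-TBS) | [C@@H]23C(=O)N4C[C@@H](CCC5=C2[C@@H](OC(=O)OC(C)(C)C)CC5)[C@]3(CO[Si](C)(C)C(C)(C)C)CC[C@@H](O[Si](C)(C)C(C)(C)C)[C@H](C)C4 | intermediate
41 | methyl acrylate | C=CC(=O)OC | starting material
42 | pentacyclic methyl ester with the C14 ester exo (14-epimer; 2,21-bis-O-TBS) | COC(=O)[C@H]1C[C@@]23C(=O)N4C[C@@H](CCC5=C2[C@@H]1CC5)[C@]3(CO[Si](C)(C)C(C)(C)C)CC[C@@H](O[Si](C)(C)C(C)(C)C)[C@H](C)C4 | intermediate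
43 | pentacyclic methyl ester with the target C14 configuration (2,21-bis-O-TBS) | COC(=O)[C@@H]1C[C@@]23C(=O)N4C[C@@H](CCC5=C2[C@@H]1CC5)[C@]3(CO[Si](C)(C)C(C)(C)C)CC[C@@H](O[Si](C)(C)C(C)(C)C)[C@H](C)C4 | intermediate
44 | C2,C21-diol (21-deacetyl target) | COC(=O)[C@@H]1C[C@@]23C(=O)N4C[C@@H](CCC5=C2[C@@H]1CC5)[C@]3(CO)CC[C@@H](O)[C@H](C)C4 | intermediate
45 | CNP0296366.1 | COC(=O)[C@@H]1C[C@@]23C(=O)N4C[C@@H](CCC5=C2[C@@H]1CC5)[C@]3(COC(C)=O)CC[C@@H](O)[C@H](C)C4 | target

**Step count and risks**

Total step count: 30. Longest linear sequence: 22 steps (steps 9–30, from 12 and 13 to 45).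

Steps most likely to fail:

1. Step 27 (proposed new method). The bridgehead C8–H may not be removed fast enough, so that the π‑allyl complex loses a β‑hydrogen to give a cyclopentadiene, or the enolate may close through palladium (inner sphere) and invert C15. The fallback uses known chemistry, sets out from 37 and returns at 42. The C8 methylene of 37 is alkylated while it is not yet a bridgehead (LDA, HMPA, THF, −78 °C; trimethyl 3-bromoorthopropionate) to give the C8‑alkylated lactam F1. The palladium‑catalysed α‑alkenylation of step 24 (Pd2(dba)3, Xantphos, KHMDS) then closes ring S and forms the quaternary C8 in the tetracyclic orthoester F2. Aqueous acetic acid hydrolyses the orthoester to the methyl ester and cleaves the TES ether to give the hydroxy ester F3. Boc2O/DMAP gives the allylic carbonate F4. LiHMDS (THF, −78 °C) then Pd(PPh3)4 closes ring E by intramolecular allylic alkylation of the lithium ester enolate, giving 42 (any 43 formed alongside is carried through step 28 as well).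

2. Step 24. Reductive elimination from the eight‑membered palladacycle may be slower than protodehalogenation of the vinyl bromide or decomposition of the enolate. The fallback sets out from 37 and returns at 38. LiHMDS then 1,2-dibromotetrachloroethane gives the α‑bromo lactam F5. A nickel‑catalysed reductive cross‑electrophile coupling (NiBr2·glyme, 4,4′-di-tert-butyl-2,2′-bipyridine, Mn, DMA) then joins C8 and C9 through a C8 radical instead of an enolate.

3. Step 20. Metathesis at the vinyl group on quaternary C5 may be too slow for a nine‑membered ring, so that intermolecular dimerisation wins. The fallback sets out from 32 and returns at 33. Ozonolysis of both vinyl groups (O3, CH2Cl2, −78 °C; PPh3) gives the dialdehyde F6. An intramolecular McMurry coupling with low‑valent titanium (TiCl3(DME)1.5, Zn–Cu, DME, reflux, high dilution) then forms the C3=C4 bond, giving 33 (any E isomer is reduced to 34 in step 21 as well).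

Further compounds
F1 | step 27 | C8-(3,3,3-trimethoxypropyl) derivative of 37 (C8 epimers) | O=C1C(CCC(OC)(OC)OC)[C@]2(CO[Si](C)(C)C(C)(C)C)[C@H](CCC3=C(Br)[C@@H](O[Si](CC)(CC)CC)CC3)CN1C[C@@H](C)[C@H](O[Si](C)(C)C(C)(C)C)CC2
F2 | step 27 | tetracyclic lactam with quaternary C8 bearing the 3,3,3-trimethoxypropyl chain and 15-O-TES | COC(OC)(OC)CC[C@@]23C(=O)N4C[C@@H](CCC5=C2[C@@H](O[Si](CC)(CC)CC)CC5)[C@]3(CO[Si](C)(C)C(C)(C)C)CC[C@@H](O[Si](C)(C)C(C)(C)C)[C@H](C)C4
F3 | step 27 | tetracyclic C15 alcohol with the C8 methyl propanoate chain | COC(=O)CC[C@@]23C(=O)N4C[C@@H](CCC5=C2[C@@H](O)CC5)[C@]3(CO[Si](C)(C)C(C)(C)C)CC[C@@H](O[Si](C)(C)C(C)(C)C)[C@H](C)C4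
F4 | step 27 | tetracyclic C15 tert-butyl carbonate with the C8 methyl propanoate chain | COC(=O)CC[C@@]23C(=O)N4C[C@@H](CCC5=C2[C@@H](OC(=O)OC(C)(C)C)CC5)[C@]3(CO[Si](C)(C)C(C)(C)C)CC[C@@H](O[Si](C)(C)C(C)(C)C)[C@H](C)C4
F5 | step 24 | C8-bromo derivative of 37 (C8 epimers) | O=C1C(Br)[C@]2(CO[Si](C)(C)C(C)(C)C)[C@H](CCC3=C(Br)[C@@H](O[Si](CC)(CC)CC)CC3)CN1C[C@@H](C)[C@H](O[Si](C)(C)C(C)(C)C)CC2
F6 | step 20 | dialdehyde from 32 (C3 and C4 as formyl groups) | O=C1C[C@](C=O)(CO[Si](C)(C)C(C)(C)C)[C@H](CCOCc2ccccc2)CN1C[C@@H](C)[C@H](O[Si](C)(C)C(C)(C)C)C=O
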